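**Retrosynthetic overview**

1. The route rests on ring C of the flavonol (O1–C2–C3–C4–C4a–C8a). Without C3 this ring is the furan ring of a 2-aryl-3-oxybenzofuran, so C3 is brought in last as a carbene carbon that ends up between C2 and C4.
2. Target 22 ⇐ removal of four MOM acetals ⇐ 3'-O-prenylation ⇐ hydrogenolysis of a 3'-O-benzyl stand-in ⇐ C3–Br to C3–OH through a boronate ⇐ 3-bromoflavone 14.
3. 14 ⇐ dibromocarbene (from bromoform 11) plus 3-siloxybenzofuran 10; C2–C3 and C3–C4 are formed and the furan is expanded to the pyranone.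
4. 10 ⇐ benzylic-carbanion acylation of the aryl benzyl ether ester 8 (closes the furan ring) ⇐ Mitsunobu union of ring A phenol 2 and ring B alcohol 6.
5. Ring order: rings A and B come from benzaldehydes 1 and 3; the furan ring is closed in step 7 and becomes ring C in step 8.

Key step: step 8

Remark on the chemistry: the target has no stereocentre; intermediate 12 is racemic and necessarily cis-fused, and its stereocentres vanish in the same step.

**Route**

Step 1
Reactants: 1 2,4,5-trihydroxybenzaldehyde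
Product: 2 2-hydroxy-4,5-bis(methoxymethoxy)benzaldehyde
Conditions: MOMCl (2.1 equiv), K2CO3, acetone, 0 °C → rt
Reagents that add atoms: chloromethyl methyl ether, COCCl
Why: The 2-OH is hydrogen-bonded to the aldehyde and its phenoxide is the least nucleophilic, so Williamson-type O-alkylation with two equivalents of MOMCl should stop at the 4,5-bis-acetal.

Step 2
Reactants: 3 3,4-dihydroxybenzaldehyde
Product: 4 3-hydroxy-4-(methoxymethoxy)benzaldehyde
Conditions: MOMCl (1.05 equiv), K2CO3, acetone, 0 °C → rt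
Reagents that add atoms: chloromethyl methyl ether, COCCl
Why: The 4-OH, para to the aldehyde, is the more acidic catechol hydroxyl and should be alkylated first under mild carbonate conditions (regioselective Williamson etherification).

Step 3
Reactants: 4 3-hydroxy-4-(methoxymethoxy)benzaldehyde
Product: 5 3-(benzyloxy)-4-(methoxymethoxy)benzaldehyde
Conditions: BnBr, K2CO3, DMF, rt
Reagents that add atoms: benzyl bromide, BrCc1ccccc1
Why: Williamson benzylation of the remaining phenol installs a carbene-inert, hydrogenolysable stand-in for the prenyl ether.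

Step 4
Reactants: 5 3-(benzyloxy)-4-(methoxymethoxy)benzaldehyde
Product: 6 [3-(benzyloxy)-4-(methoxymethoxy)phenyl]methanol
Conditions: NaBH4, MeOH, 0 °C
Reagents that add atoms: none
Why: Borohydride reduction of the aryl aldehyde gives the benzylic alcohol while the acetal and benzyl ethers are inert.

Step 5
Reactants: 2 2-hydroxy-4,5-bis(methoxymethoxy)benzaldehyde; 6 [3-(benzyloxy)-4-(methoxymethoxy)phenyl]methanol
Product: 7 2-{[3-(benzyloxy)-4-(methoxymethoxy)benzyl]oxy}-4,5-bis(methoxymethoxy)benzaldehyde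
Conditions: PPh3, DIAD, THF, 0 °C → rt
Reagents that add atoms: none
Why: Mitsunobu etherification joins the acidic salicylaldehyde phenol to the activated primary benzylic alcohol and avoids isolating a labile electron-rich benzyl halide.

Step 6
Reactants: 7 2-{[3-(benzyloxy)-4-(methoxymethoxy)benzyl]oxy}-4,5-bis(methoxymethoxy)benzaldehyde
Product: 8 methyl 2-{[3-(benzyloxy)-4-(methoxymethoxy)benzyl]oxy}-4,5-bis(methoxymethoxy)benzoate
Conditions: I2, KOH, MeOH, 0 °C
Reagents that add atoms: methanol, CO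
Why: Oxidative esterification of the aryl aldehyde through the hypoiodite of its methyl hemiacetal proceeds in a basic medium that leaves ethers and acetals untouched.

Step 7
Reactants: 8 methyl 2-{[3-(benzyloxy)-4-(methoxymethoxy)benzyl]oxy}-4,5-bis(methoxymethoxy)benzoate
Product: 10 tert-butyl{2-[3-(benzyloxy)-4-(methoxymethoxy)phenyl]-5,6-bis(methoxymethoxy)benzofuran-3-yloxy}dimethylsilane, via lithium benzofuran-3-olate 9 (not isolated)
Conditions: LiN(iPr)2 (2.5 equiv), THF, −78 → −20 °C; then TBSCl, DMPU, −78 °C → rt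
Reagents that add atoms: tert-butyldimethylsilyl chloride, CC(C)(C)[Si](C)(C)Cl
Why: Deprotonation of the ArO–CH2–Ar position, steered by lithium coordination to the ortho ester, and 5-exo-trig attack on the ester (intramolecular Claisen-type acylation) should give the 2-arylbenzofuran-3(2H)-one, which is deprotonated at once to the aromatic olate 9 (the driving force) and O-silylated in the same flask so that the air-sensitive ketone is never handled.

Step 8
Reactants: 10 tert-butyl{2-[3-(benzyloxy)-4-(methoxymethoxy)phenyl]-5,6-bis(methoxymethoxy)benzofuran-3-yloxy}dimethylsilane; 11 bromoform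
Product: 14 2-[3-(benzyloxy)-4-(methoxymethoxy)phenyl]-3-bromo-6,7-bis(methoxymethoxy)-4H-chromen-4-one, via gem-dibromocyclopropane adduct 12 (not isolated), via 3-bromo-4-siloxyflavylium bromide 13 (not isolated)
Conditions: CHBr3 (2 equiv), KOtBu (3 equiv, in portions), toluene, −30 °C → rt
Reagents that add atoms: bromoform (compound 11), BrC(Br)Br
Why: Proposed new method: dibromocarbene, formed from bromoform by α-elimination, should add as an electrophile in a concerted [2+1] step to the C2=C3 bond of 10 to give the cis-fused cyclopropane 12; loss of the bromide syn to the five-membered ring, concerted with disrotatory two-electron opening of the cyclopropane, cleaves the former C2–C3 bond and gives the 3-bromo-4-siloxyflavylium ion 13, from which bromide or tert-butoxide removes silicon to leave the C4 carbonyl. The closest known reactions are the Ciamician–Dennstedt one-carbon ring expansion of indoles and benzofurans with dihalocarbenes and the homologation of silyl enol ethers through dihalocyclopropanes to α-halo enones; their combination on a 2-aryl-3-siloxybenzofuran is untested. Ring C is closed not by a cyclisation but by ring expansion of the furan: the carbene carbon is inserted between the old C2 and the old C3 (now C4), and both new bonds (C2–C3 and C3–C4) are made in the cycloaddition. No stereocentre is set, because the two stereocentres of racemic 12 disappear on opening. The step needs site selectivity (the enol ether bond rather than the alkoxyarenes or the benzylic and acetal C–H bonds) and one direction of opening; the C2=C3 bond carries two oxygen donors (O1 and the siloxy oxygen) and is the most nucleophilic π bond, and the same two oxygens stabilise the pyrylium-type cation so that only the endocyclic bond breaks. Excess KOtBu captures the silyl bromide so that no acid forms near the MOM acetals, and the benzyl ether replaces the prenyl ether because a prenyl alkene would compete for the carbene.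

Step 9
Reactants: 14 2-[3-(benzyloxy)-4-(methoxymethoxy)phenyl]-3-bromo-6,7-bis(methoxymethoxy)-4H-chromen-4-one
Product: 15 2-[3-(benzyloxy)-4-(methoxymethoxy)phenyl]-6,7-bis(methoxymethoxy)-3-(4,4,5,5-tetramethyl-1,3,2-dioxaborolan-2-yl)-4H-chromen-4-one
Conditions: B2pin2, PdCl2(dppf) (5 mol%), KOAc, 1,4-dioxane, 85 °C
Reagents that add atoms: bis(pinacolato)diboron, CC1(C)OB(OC1(C)C)B1OC(C)(C)C(C)(C)O1
Why: Miyaura borylation (oxidative addition of zerovalent palladium into the activated C3–Br bond, acetate-assisted transmetalation, reductive elimination) runs under near-neutral conditions and so avoids the ring contraction to aurones that nucleophilic bases cause with 3-bromoflavones.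

Step 10
Reactants: 15 2-[3-(benzyloxy)-4-(methoxymethoxy)phenyl]-6,7-bis(methoxymethoxy)-3-(4,4,5,5-tetramethyl-1,3,2-dioxaborolan-2-yl)-4H-chromen-4-one
Product: 16 2-[3-(benzyloxy)-4-(methoxymethoxy)phenyl]-3-hydroxy-6,7-bis(methoxymethoxy)-4H-chromen-4-one
Conditions: 30% H2O2, aq. NaOH, THF, 0 °C
Reagents that add atoms: hydrogen peroxide, OO
Why: Boronate oxidation (hydroperoxide adds to boron and C3 migrates from boron to oxygen) should give the flavonol, which tolerates cold alkaline peroxide as in the Algar–Flynn–Oyamada reaction.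

Step 11
Reactants: 16 2-[3-(benzyloxy)-4-(methoxymethoxy)phenyl]-3-hydroxy-6,7-bis(methoxymethoxy)-4H-chromen-4-one
Product: 17 2-[3-(benzyloxy)-4-(methoxymethoxy)phenyl]-3,6,7-tris(methoxymethoxy)-4H-chromen-4-one
Conditions: MOMCl, iPr2NEt, CH2Cl2, 0 °C → rt
Reagents that add atoms: chloromethyl methyl ether, COCCl
Why: O-alkylation of the acidic 3-OH as its MOM acetal (Williamson-type) masks it against the later prenylation and lets all four acetals be removed together at the end.

Step 12
Reactants: 17 2-[3-(benzyloxy)-4-(methoxymethoxy)phenyl]-3,6,7-tris(methoxymethoxy)-4H-chromen-4-one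
Product: 18 2-[3-hydroxy-4-(methoxymethoxy)phenyl]-3,6,7-tris(methoxymethoxy)-4H-chromen-4-one
Conditions: H2 (1 atm), 10% Pd/C, EtOAc, rt
Reagents that add atoms: none
Why: Catalytic hydrogenolysis cleaves the benzyl aryl ether, while the tetrasubstituted conjugated C2=C3 bond of the chromone and the MOM acetals should not react in a neutral solvent.

Step 13
Reactants: 18 2-[3-hydroxy-4-(methoxymethoxy)phenyl]-3,6,7-tris(methoxymethoxy)-4H-chromen-4-one; 19 1-bromo-3-methylbut-2-ene
Product: 20 3,6,7-tris(methoxymethoxy)-2-[4-(methoxymethoxy)-3-(3-methylbut-2-enyloxy)phenyl]-4H-chromen-4-one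
Conditions: K2CO3, DMF, rt
Reagents that add atoms: 1-bromo-3-methylbut-2-ene (compound 19), CC(C)=CCBr
Why: Williamson O-alkylation (SN2) of the only free phenol with the primary allylic bromide fixes the prenyl group on the 3'-oxygen, because the neighbouring 4'-O-MOM acetal cannot migrate.

Step 14
Reactants: 20 3,6,7-tris(methoxymethoxy)-2-[4-(methoxymethoxy)-3-(3-methylbut-2-enyloxy)phenyl]-4H-chromen-4-one
Product: 22 3,6,7-trihydroxy-2-[4-hydroxy-3-(3-methylbut-2-enyloxy)phenyl]-4H-chromen-4-one (target), via tetrakis(trimethylsilyl) ether 21 (not isolated)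
Conditions: TMSOTf, 2,2'-bipyridyl, MeCN, 0 °C → rt; then H2O
Reagents that add atoms: none
Why: The TMSOTf–2,2'-bipyridyl complex converts aryl MOM ethers into aryl trimethylsilyl ethers that water hydrolyses to the phenols (chemoselective acetal deprotection), and with no protic acid present the acid-labile aryl prenyl ether, which HCl/methanol would cleave, should survive.

**Compound list**

1 | 2,4,5-trihydroxybenzaldehyde | O=Cc1cc(O)c(O)cc1O | starting material
2 | 2-hydroxy-4,5-bis(methoxymethoxy)benzaldehyde | O=Cc1cc(OCOC)c(OCOC)cc1O | intermediate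
3 | 3,4-dihydroxybenzaldehyde | O=Cc1ccc(O)c(O)c1 | starting material
4 | 3-hydroxy-4-(methoxymethoxy)benzaldehyde | O=Cc1ccc(OCOC)c(O)c1 | intermediate
5 | 3-(benzyloxy)-4-(methoxymethoxy)benzaldehyde | O=Cc1ccc(OCOC)c(OCc2ccccc2)c1 | intermediate
6 | [3-(benzyloxy)-4-(methoxymethoxy)phenyl]methanol | OCc1ccc(OCOC)c(OCc2ccccc2)c1 | intermediate
7 | 2-{[3-(benzyloxy)-4-(methoxymethoxy)benzyl]oxy}-4,5-bis(methoxymethoxy)benzaldehyde | O=Cc1cc(OCOC)c(OCOC)cc1OCc1ccc(OCOC)c(OCc2ccccc2)c1 | intermediate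
8 | methyl 2-{[3-(benzyloxy)-4-(methoxymethoxy)benzyl]oxy}-4,5-bis(methoxymethoxy)benzoate | COC(=O)c1cc(OCOC)c(OCOC)cc1OCc1ccc(OCOC)c(OCc2ccccc2)c1 | intermediate
9 | lithium 2-[3-(benzyloxy)-4-(methoxymethoxy)phenyl]-5,6-bis(methoxymethoxy)benzofuran-3-olate | [Li+].[O-]c1c(-c2ccc(OCOC)c(OCc3ccccc3)c2)oc2cc(OCOC)c(OCOC)cc12 | intermediate
10 | tert-butyl{2-[3-(benzyloxy)-4-(methoxymethoxy)phenyl]-5,6-bis(methoxymethoxy)benzofuran-3-yloxy}dimethylsilane | CC(C)(C)[Si](C)(C)Oc1c(-c2ccc(OCOC)c(OCc3ccccc3)c2)oc2cc(OCOC)c(OCOC)cc12 | intermediate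
11 | bromoform | BrC(Br)Br | starting material
12 | 1,1-dibromo-1a-[3-(benzyloxy)-4-(methoxymethoxy)phenyl]-6b-(tert-butyldimethylsilyloxy)-4,5-bis(methoxymethoxy)-1a,6b-dihydro-1H-cyclopropa[b]benzofuran (racemic, cis-fused) | CC(C)(C)[Si](C)(C)OC12c3cc(OCOC)c(OCOC)cc3OC1(c1ccc(OCOC)c(OCc3ccccc3)c1)C2(Br)Br | intermediate
13 | 2-[3-(benzyloxy)-4-(methoxymethoxy)phenyl]-3-bromo-4-(tert-butyldimethylsilyloxy)-6,7-bis(methoxymethoxy)chromenylium bromide | [Br-].CC(C)(C)[Si](C)(C)Oc1c(Br)c(-c2ccc(OCOC)c(OCc3ccccc3)c2)[o+]c2cc(OCOC)c(OCOC)cc12 | intermediate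
14 | 2-[3-(benzyloxy)-4-(methoxymethoxy)phenyl]-3-bromo-6,7-bis(methoxymethoxy)-4H-chromen-4-one | COCOc1ccc(-c2oc3cc(OCOC)c(OCOC)cc3c(=O)c2Br)cc1OCc1ccccc1 | intermediate
15 | 2-[3-(benzyloxy)-4-(methoxymethoxy)phenyl]-6,7-bis(methoxymethoxy)-3-(4,4,5,5-tetramethyl-1,3,2-dioxaborolan-2-yl)-4H-chromen-4-one | COCOc1ccc(-c2oc3cc(OCOC)c(OCOC)cc3c(=O)c2B2OC(C)(C)C(C)(C)O2)cc1OCc1ccccc1 | intermediate
16 | 2-[3-(benzyloxy)-4-(methoxymethoxy)phenyl]-3-hydroxy-6,7-bis(methoxymethoxy)-4H-chromen-4-one | COCOc1ccc(-c2oc3cc(OCOC)c(OCOC)cc3c(=O)c2O)cc1OCc1ccccc1 | intermediate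
17 | 2-[3-(benzyloxy)-4-(methoxymethoxy)phenyl]-3,6,7-tris(methoxymethoxy)-4H-chromen-4-one | COCOc1ccc(-c2oc3cc(OCOC)c(OCOC)cc3c(=O)c2OCOC)cc1OCc1ccccc1 | intermediate
18 | 2-[3-hydroxy-4-(methoxymethoxy)phenyl]-3,6,7-tris(methoxymethoxy)-4H-chromen-4-one | COCOc1ccc(-c2oc3cc(OCOC)c(OCOC)cc3c(=O)c2OCOC)cc1O | intermediate
19 | 1-bromo-3-methylbut-2-ene (prenyl bromide) | CC(C)=CCBr | starting material
20 | 3,6,7-tris(methoxymethoxy)-2-[4-(methoxymethoxy)-3-(3-methylbut-2-enyloxy)phenyl]-4H-chromen-4-one | COCOc1ccc(-c2oc3cc(OCOC)c(OCOC)cc3c(=O)c2OCOC)cc1OCC=C(C)C | intermediate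
21 | 2-[3-(3-methylbut-2-enyloxy)-4-(trimethylsilyloxy)phenyl]-3,6,7-tris(trimethylsilyloxy)-4H-chromen-4-one | CC(C)=CCOc1cc(-c2oc3cc(O[Si](C)(C)C)c(O[Si](C)(C)C)cc3c(=O)c2O[Si](C)(C)C)ccc1O[Si](C)(C)C | intermediate
22 | 3,6,7-trihydroxy-2-[4-hydroxy-3-(3-methylbut-2-enyloxy)phenyl]-4H-chromen-4-one (CNP0086069.0) | CC(C)=CCOc1cc(-c2oc3cc(O)c(O)cc3c(=O)c2O)ccc1O | target

**Step count and risks**

Total step count: 14. Longest linear sequence: 13 steps (from 3 through steps 2–14).

Steps most likely to fail: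

1. Step 8 (Proposed new method). The carbene may be used up by insertion into benzylic or acetal C–H bonds, tert-butoxide may strip the silyl group before cyclopropanation, or the bromoflavone may undergo base-induced ring contraction. The fallback uses known chemistry, sets out from 2 and 5, and comes back at 16. Aldehyde 2 is treated with MeMgBr (THF, 0 °C) to give racemic 1-[2-hydroxy-4,5-bis(methoxymethoxy)phenyl]ethanol F1. MnO2 (CH2Cl2, rt) oxidises it to 1-[2-hydroxy-4,5-bis(methoxymethoxy)phenyl]ethanone F2. Claisen–Schmidt condensation of F2 with aldehyde 5 (KOH, EtOH, rt) gives (E)-3-[3-(benzyloxy)-4-(methoxymethoxy)phenyl]-1-[2-hydroxy-4,5-bis(methoxymethoxy)phenyl]prop-2-en-1-one F3. Algar–Flynn–Oyamada oxidation (H2O2, NaOH, MeOH, 0 °C → rt) then closes the pyranone and installs the 3-OH, giving flavonol 16 directly.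

2. Step 7. Benzylic deprotonation may be slow, so that amide attack on the ester, deprotonation at the other benzyl ether, or air oxidation at C2 before silylation takes over. The fallback sets out from 7 and comes back at 10, building the benzofuran at a lower oxidation level and adding the C3 oxygen afterwards. Aldehyde 7 is cyclised and dehydrated with the phosphazene base P4-t-Bu (toluene, rt → 80 °C) to 2-[3-(benzyloxy)-4-(methoxymethoxy)phenyl]-5,6-bis(methoxymethoxy)benzofuran F4. NBS (DMF, 0 °C) brominates C3 to give 2-[3-(benzyloxy)-4-(methoxymethoxy)phenyl]-3-bromo-5,6-bis(methoxymethoxy)benzofuran F5. Bromine–lithium exchange (n-BuLi, THF, −78 °C) and B(OMe)3 give dimethyl {2-[3-(benzyloxy)-4-(methoxymethoxy)phenyl]-5,6-bis(methoxymethoxy)benzofuran-3-yl}boronate F6. H2O2/NaOH oxidises it to racemic 2-[3-(benzyloxy)-4-(methoxymethoxy)phenyl]-5,6-bis(methoxymethoxy)benzofuran-3(2H)-one F7. Deprotonation with KN(SiMe3)2 (THF, −78 °C) and TBSCl return silyl enol ether 10.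

3. Step 14. The allylic C–O bond of the prenyl ether may ionise under the silyl triflate, or cleavage of the four acetals may stay incomplete. The fallback sets out from 16 and comes back at 22, exchanging the acetals for base-labile esters before the prenyl group is introduced. HCl in MeOH/THF (50 °C) removes the three MOM groups of 16 to give 2-[3-(benzyloxy)-4-hydroxyphenyl]-3,6,7-trihydroxy-4H-chromen-4-one F8. PivCl, Et3N and DMAP (CH2Cl2) give 2-[3-(benzyloxy)-4-(pivaloyloxy)phenyl]-3,6,7-tris(pivaloyloxy)-4H-chromen-4-one F9. Hydrogenolysis (H2, 10% Pd/C, EtOAc) gives 2-[3-hydroxy-4-(pivaloyloxy)phenyl]-3,6,7-tris(pivaloyloxy)-4H-chromen-4-one F10; the hindered pivalate is chosen because it is slow to migrate between the catechol oxygens. Neutral Mitsunobu etherification with 3-methylbut-2-en-1-ol (PPh3, DIAD, THF) gives 2-[3-(3-methylbut-2-enyloxy)-4-(pivaloyloxy)phenyl]-3,6,7-tris(pivaloyloxy)-4H-chromen-4-one F11. Methanolysis (K2CO3, MeOH, rt, under argon) then gives target 22.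

**Further compounds**

F1 | step 8 | 1-[2-hydroxy-4,5-bis(methoxymethoxy)phenyl]ethanol (racemic) | CC(O)c1cc(OCOC)c(OCOC)cc1O
F2 | step 8 | 1-[2-hydroxy-4,5-bis(methoxymethoxy)phenyl]ethanone | CC(=O)c1cc(OCOC)c(OCOC)cc1O
F3 | step 8 | (E)-3-[3-(benzyloxy)-4-(methoxymethoxy)phenyl]-1-[2-hydroxy-4,5-bis(methoxymethoxy)phenyl]prop-2-en-1-one | O=C(/C=C/c1ccc(OCOC)c(OCc2ccccc2)c1)c1cc(OCOC)c(OCOC)cc1O
F4 | step 7 | 2-[3-(benzyloxy)-4-(methoxymethoxy)phenyl]-5,6-bis(methoxymethoxy)benzofuran | COCOc1ccc(-c2cc3cc(OCOC)c(OCOC)cc3o2)cc1OCc1ccccc1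
F5 | step 7 | 2-[3-(benzyloxy)-4-(methoxymethoxy)phenyl]-3-bromo-5,6-bis(methoxymethoxy)benzofuran | COCOc1ccc(-c2oc3cc(OCOC)c(OCOC)cc3c2Br)cc1OCc1ccccc1
F6 | step 7 | dimethyl {2-[3-(benzyloxy)-4-(methoxymethoxy)phenyl]-5,6-bis(methoxymethoxy)benzofuran-3-yl}boronate | COB(OC)c1c(-c2ccc(OCOC)c(OCc3ccccc3)c2)oc2cc(OCOC)c(OCOC)cc12
F7 | step 7 | 2-[3-(benzyloxy)-4-(methoxymethoxy)phenyl]-5,6-bis(methoxymethoxy)benzofuran-3(2H)-one (racemic) | O=C1C(c2ccc(OCOC)c(OCc3ccccc3)c2)Oc2cc(OCOC)c(OCOC)cc12
F8 | step 14 | 2-[3-(benzyloxy)-4-hydroxyphenyl]-3,6,7-trihydroxy-4H-chromen-4-one | O=c1c(O)c(-c2ccc(O)c(OCc3ccccc3)c2)oc2cc(O)c(O)cc12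
F9 | step 14 | 2-[3-(benzyloxy)-4-(pivaloyloxy)phenyl]-3,6,7-tris(pivaloyloxy)-4H-chromen-4-one | CC(C)(C)C(=O)Oc1ccc(-c2oc3cc(OC(=O)C(C)(C)C)c(OC(=O)C(C)(C)C)cc3c(=O)c2OC(=O)C(C)(C)C)cc1OCc1ccccc1
F10 | step 14 | 2-[3-hydroxy-4-(pivaloyloxy)phenyl]-3,6,7-tris(pivaloyloxy)-4H-chromen-4-one | CC(C)(C)C(=O)Oc1ccc(-c2oc3cc(OC(=O)C(C)(C)C)c(OC(=O)C(C)(C)C)cc3c(=O)c2OC(=O)C(C)(C)C)cc1O
F11 | step 14 | 2-[3-(3-methylbut-2-enyloxy)-4-(pivaloyloxy)phenyl]-3,6,7-tris(pivaloyloxy)-4H-chromen-4-one | CC(C)=CCOc1cc(-c2oc3cc(OC(=O)C(C)(C)C)c(OC(=O)C(C)(C)C)cc3c(=O)c2OC(=O)C(C)(C)C)ccc1OC(=O)C(C)(C)C
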